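**Assumption and conventions (one line):** the SMILES is read as the 8‑O‑angelate [(Z)‑2‑methylbut‑2‑enoate] of a (1R,3S,4R,6R,7S,8R,10S)‑1,10‑cis‑epoxy‑germacran‑12,6‑olide; germacrane numbering (C1–C15) is used in descriptions; PMB = 4‑methoxybenzyl, TES = triethylsilyl, TMS = trimethylsilyl.

## Retrosynthetic overview

1. Endgame: PMB removal; the C4/C15 diol comes from osmylation of a 4(15)‑exocyclic methylene, anti to O3.
2. Key disconnection C5–C6 together with O6–C12: a chromium‑mediated intramolecular allylation of a C6 aldehyde by a 2‑(chloromethyl)allyl unit, the alkoxide lactonising in the same flask, so the ten‑membered carbocycle and the α‑methylene lactone form together.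
3. Before that, on the open chain: the 1,10‑epoxide (first ring) by C8‑hydroxyl‑directed vanadium epoxidation, then the angelate.
4. C7–C8: asymmetric 2‑(methoxycarbonyl)allylation joining a C8 aldehyde (C1–C5, C8–C10, C14, C15) with a Baylis–Hillman‑derived bromide (C6, C7, C11–C13).
5. Aldehyde half: butynal acetal plus oxirane, iron‑catalysed methylmagnesiation (Z‑alkene), asymmetric isopropenylation (C3). Ring order: epoxide first, then carbocycle and lactone simultaneously.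

## Route

Step 1
Reactants: 1 4,4‑diethoxybut‑1‑yne; 2 oxirane
Product: 3 6,6‑diethoxyhex‑3‑yn‑1‑ol
Conditions: n‑BuLi, THF, −78 °C; then 2, DMPU, −78 °C → rt; H2O
Reagents that add atoms: none
Why: Lithium acetylide opening of ethylene oxide (alkynylation of an epoxide) gives the homopropargylic alcohol needed to direct the next step; the acetal is inert to the base.

Step 2
Reactants: 3 6,6‑diethoxyhex‑3‑yn‑1‑ol
Product: 4 (3Z)‑6,6‑diethoxy‑4‑methylhex‑3‑en‑1‑ol
Conditions: MeMgBr (4 equiv), Fe(acac)3 (15 mol %), THF, −20 → 0 °C; H2O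
Reagents that add atoms: methylmagnesium bromide, C[Mg]Br
Why: Alkoxide‑directed iron‑catalysed syn‑carbomagnesiation of a homopropargylic alcohol puts methyl on the distal alkyne carbon (C10) and magnesium on C1 in a five‑membered chelate, so protonolysis leaves the two chain arms cis (Z).

Step 3
Reactants: 4 (3Z)‑6,6‑diethoxy‑4‑methylhex‑3‑en‑1‑ol
Product: 5 (3Z)‑6,6‑diethoxy‑4‑methylhex‑3‑enal
Conditions: Dess–Martin periodinane, pyridine, CH2Cl2, 0 °C; used crude
Reagents that add atoms: none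
Why: Buffered Dess–Martin oxidation gives the β,γ‑unsaturated aldehyde without acid or base that would move the Z‑alkene into conjugation.

Step 4
Reactants: 5 (3Z)‑6,6‑diethoxy‑4‑methylhex‑3‑enal; 6 2‑bromopropene
Product: 8 (3S,5Z)‑8,8‑diethoxy‑2,6‑dimethylocta‑1,5‑dien‑3‑ol, via trimethylsilyl ether 7 (not isolated)
Conditions: 6, CrCl2 (10 mol %), NiCl2 (2 mol %), chiral oxazoline–sulfonamide ligand (12 mol %), Et3N (12 mol %), Mn, TMSCl, THF, rt; then K2CO3 (cat.), MeOH, 0 °C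
Reagents that add atoms: none
Why: Catalytic asymmetric Nozaki–Hiyama–Kishi alkenylation under neutral conditions; the ligand antipode is chosen to deliver the 3S carbinol (reagent control, checked by Mosher analysis) and the aldehyde does not isomerise.

Step 5
Reactants: 8 (3S,5Z)‑8,8‑diethoxy‑2,6‑dimethylocta‑1,5‑dien‑3‑ol
Product: 9 (3S,5Z)‑8,8‑diethoxy‑3‑(PMB‑oxy)‑2,6‑dimethylocta‑1,5‑diene
Conditions: NaH, PMBCl, n‑Bu4NI (cat.), THF/DMF, 0 °C → rt
Reagents that add atoms: 4‑methoxybenzyl chloride, COc1ccc(CCl)cc1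
Why: Williamson etherification blocks O3, so it can neither direct the later vanadium epoxidation to the neighbouring alkene nor be oxidised; the stereocentre is untouched.

Step 6
Reactants: 9 (3S,5Z)‑8,8‑diethoxy‑3‑(PMB‑oxy)‑2,6‑dimethylocta‑1,5‑diene
Product: 10 (3Z,6S)‑6‑(PMB‑oxy)‑3,7‑dimethylocta‑3,7‑dienal
Conditions: 10 % aq. oxalic acid on SiO2, CH2Cl2, rt; used at once
Reagents that add atoms: water, O
Why: Mild heterogeneous acetal hydrolysis frees the C8 aldehyde while sparing the allylic PMB ether and the skipped Z‑alkene.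

Step 7
Reactants: 11 1,4‑dioxane‑2,5‑diol (glycolaldehyde dimer)
Product: 12 (TES‑oxy)acetaldehyde
Conditions: TESCl, imidazole, CH2Cl2/DMF, 0 °C → rt
Reagents that add atoms: chlorotriethylsilane, CC[Si](CC)(CC)Cl
Why: The dimer equilibrates with monomeric glycolaldehyde, whose hydroxyl is silylated (two equivalents of 12 per dimer).

Step 8
Reactants: 12 (TES‑oxy)acetaldehyde; 13 methyl acrylate
Product: 14 methyl 3‑hydroxy‑2‑methylidene‑4‑(TES‑oxy)butanoate (racemic)
Conditions: 13 (excess), DABCO (cat.), neat, rt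
Reagents that add atoms: none
Why: Morita–Baylis–Hillman reaction, fast with an α‑oxygenated aldehyde; the carbinol centre is erased in the next step.

Step 9
Reactants: 14 methyl 3‑hydroxy‑2‑methylidene‑4‑(TES‑oxy)butanoate
Product: 15 methyl (2Z)‑2‑(bromomethyl)‑4‑(TES‑oxy)but‑2‑enoate
Conditions: NBS, Me2S, CH2Cl2, 0 °C → rt
Reagents that add atoms: N‑bromosuccinimide, O=C1CCC(=O)N1Br
Why: Corey–Kim‑type activation with SN2′ bromide delivery gives the rearranged allyl bromide as the thermodynamic Z isomer (CH2OTES cis to CH2Br).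

Step 10
Reactants: 10 (3Z,6S)‑6‑(PMB‑oxy)‑3,7‑dimethylocta‑3,7‑dienal; 15 methyl (2Z)‑2‑(bromomethyl)‑4‑(TES‑oxy)but‑2‑enoate
Product: 17 methyl (3S,4R,6Z,9S)‑4‑hydroxy‑9‑(PMB‑oxy)‑6,10‑dimethyl‑2‑methylidene‑3‑[(TES‑oxy)methyl]undeca‑6,10‑dienoate, via trimethylsilyl ether 16 (not isolated)
Conditions: CrCl2 (10 mol %), chiral carbazole bis(oxazoline) ligand (12 mol %), i‑Pr2NEt (12 mol %), Mn, TMSCl, THF, 0 °C → rt; then citric acid (cat.), MeOH, 0 °C
Reagents that add atoms: none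
Why: Asymmetric Nozaki–Hiyama–Kishi 2‑(alkoxycarbonyl)allylation; the allylchromium reacts at C7 through a chair transition state with the CH2OTES arm (cis to CH2–Cr) axial, giving the 7,8‑syn adduct; the ligand antipode sets 8R, and silyl capping suppresses lactonisation onto O8.

Step 11
Reactants: 17 homoallylic alcohol from step 10
Product: 18 methyl (3S,4R)‑4‑hydroxy‑5‑[(2S,3R)‑3‑{(2S)‑2‑(PMB‑oxy)‑3‑methylbut‑3‑en‑1‑yl}‑2‑methyloxiran‑2‑yl]‑2‑methylidene‑3‑[(TES‑oxy)methyl]pentanoate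
Conditions: VO(acac)2 (5 mol %), t‑BuOOH (1.5 equiv), CH2Cl2, 0 °C → rt
Reagents that add atoms: tert‑butyl hydroperoxide, CC(C)(C)OO
Why: Homoallylic‑hydroxyl‑directed vanadium epoxidation reaches only the electron‑rich C1=C10 alkene (the isopropenyl group has no free OH nearby, the acrylate is electron‑poor); in the chair vanadate transition state C7 is equatorial and the Z‑substituted distal alkene carbon is equatorial, which delivers oxygen to give (1R,10S).

Step 12
Reactants: 18 epoxy alcohol; 19 angelic acid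
Product: 20 the C8 angelate of 18
Conditions: 19, 2,4,6‑trichlorobenzoyl chloride, Et3N, toluene, rt; then 18, 70 °C
Reagents that add atoms: none
Why: Yamaguchi mixed‑anhydride esterification without a nucleophilic catalyst keeps the Z geometry of the angelate; excess anhydride outruns the slow lactonisation of the syn γ‑hydroxy ester.

Step 13
Reactants: 20 angelate with isopropenyl group
Product: 21 the 2‑(chloromethyl)allyl analogue of 20 [C3 side chain now (2S)‑3‑(chloromethyl)‑2‑(PMB‑oxy)but‑3‑en‑1‑yl]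
Conditions: NCS, PhSeCl (10 mol %), CH2Cl2, rt
Reagents that add atoms: N‑chlorosuccinimide, O=C1CCC(=O)N1Cl
Why: Selenium‑catalysed ene‑type allylic chlorination with double‑bond transposition acts on the only electron‑rich alkene left (the isopropenyl group), since C1=C10 is already epoxidised and the acrylate and angelate are electron‑poor.

Step 14
Reactants: 21 allyl chloride with primary TES ether
Product: 22 methyl (3R,4R)‑3‑formyl‑4‑(angeloyloxy)‑5‑[(2S,3R)‑3‑{(2S)‑3‑(chloromethyl)‑2‑(PMB‑oxy)but‑3‑en‑1‑yl}‑2‑methyloxiran‑2‑yl]‑2‑methylidenepentanoate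
Conditions: (COCl)2, DMSO, CH2Cl2, −78 → −40 °C; i‑Pr2NEt, −78 → −30 °C; used at once
Reagents that add atoms: none
Why: Swern conditions cleave and oxidise a primary TES ether in one pot, so the free γ‑hydroxy acrylate (which would lactonise onto C6) is never formed; the cold hindered base limits epimerisation at C7 and loss of the β‑acyloxy group.

Step 15
Reactants: 22 chloro aldehyde
Product: 24 (1R,3S,6R,7S,8R,10S)‑8‑angeloyloxy‑1,10‑epoxy‑3‑(PMB‑oxy)germacra‑4(15),11(13)‑dien‑12,6‑olide, via chromium alkoxide 23 (not isolated)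
Conditions: CrCl2 (10 equiv), DMF/THF, 0.002 M, syringe pump, rt → 40 °C
Reagents that add atoms: none
Why: Intramolecular Nozaki–Hiyama–Kishi (Barbier‑type) allylation: the 2‑substituted allylchromium, whose two CH2 termini are equivalent, adds to the C6 aldehyde to close the ten‑membered ring with the 4(15)‑methylene in place, and the chromium alkoxide then closes onto the neighbouring methyl ester to give the lactone; Felkin–Anh addition (C8 arm anti) is reinforced by 1,3‑anti induction from the C8 acyloxy group, giving 6R and the trans‑fused lactone.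

Step 16
Reactants: 24 macrocyclic lactone
Product: 25 (1R,3S,4R,6R,7S,8R,10S)‑8‑angeloyloxy‑1,10‑epoxy‑4,15‑dihydroxy‑3‑(PMB‑oxy)germacr‑11(13)‑en‑12,6‑olide
Conditions: OsO4 (5 mol %), NMO (1.5 equiv), acetone/H2O, 0 °C
Reagents that add atoms: osmium tetroxide, O=[Os](=O)(=O)=O; N‑methylmorpholine N‑oxide, C[N+]1([O-])CCOCC1; water, O
Why: Upjohn dihydroxylation picks the only electron‑rich alkene (the exocyclic C4=C15; the α‑methylene lactone and angelate are electron‑poor) and attacks anti to the allylic C3 alkoxy group (Kishi's empirical rule, also the less hindered face), giving 4R.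

Step 17
Reactants: 25 PMB‑protected diol
Product: 26 target, (1R,3S,4R,6R,7S,8R,10S)‑8‑angeloyloxy‑1,10‑epoxy‑3,4,15‑trihydroxygermacr‑11(13)‑en‑12,6‑olide
Conditions: DDQ, CH2Cl2/pH 7 buffer, 0 °C
Reagents that add atoms: none
Why: Oxidative PMB cleavage is neutral, so the trisubstituted epoxide, the angelate and the α‑methylene lactone survive and no stereocentre is touched.

## Compound list

1 | 4,4‑diethoxybut‑1‑yne | C#CCC(OCC)OCC | starting material
2 | oxirane (ethylene oxide) | C1CO1 | starting material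
3 | 6,6‑diethoxyhex‑3‑yn‑1‑ol | OCCC#CCC(OCC)OCC | intermediate
4 | (3Z)‑6,6‑diethoxy‑4‑methylhex‑3‑en‑1‑ol | OCC/C=C(/C)CC(OCC)OCC | intermediate
5 | (3Z)‑6,6‑diethoxy‑4‑methylhex‑3‑enal | O=CC/C=C(/C)CC(OCC)OCC | intermediate
6 | 2‑bromopropene | CC(Br)=C | starting material
7 | {[(3S,5Z)‑8,8‑diethoxy‑2,6‑dimethylocta‑1,5‑dien‑3‑yl]oxy}trimethylsilane (not isolated) | C=C(C)[C@@H](O[Si](C)(C)C)C/C=C(/C)CC(OCC)OCC | intermediate
8 | (3S,5Z)‑8,8‑diethoxy‑2,6‑dimethylocta‑1,5‑dien‑3‑ol | C=C(C)[C@@H](O)C/C=C(/C)CC(OCC)OCC | intermediate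
9 | (3S,5Z)‑8,8‑diethoxy‑3‑[(4‑methoxybenzyl)oxy]‑2,6‑dimethylocta‑1,5‑diene | C=C(C)[C@@H](OCc1ccc(OC)cc1)C/C=C(/C)CC(OCC)OCC | intermediate
10 | (3Z,6S)‑6‑[(4‑methoxybenzyl)oxy]‑3,7‑dimethylocta‑3,7‑dienal | C=C(C)[C@@H](OCc1ccc(OC)cc1)C/C=C(/C)CC=O | intermediate
11 | 1,4‑dioxane‑2,5‑diol (glycolaldehyde dimer) | OC1COC(O)CO1 | starting material
12 | [(triethylsilyl)oxy]acetaldehyde | CC[Si](CC)(CC)OCC=O | intermediate
13 | methyl acrylate | C=CC(=O)OC | starting material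
14 | methyl 3‑hydroxy‑2‑methylidene‑4‑[(triethylsilyl)oxy]butanoate (racemic) | C=C(C(=O)OC)C(O)CO[Si](CC)(CC)CC | intermediate
15 | methyl (2Z)‑2‑(bromomethyl)‑4‑[(triethylsilyl)oxy]but‑2‑enoate | COC(=O)/C(CBr)=C/CO[Si](CC)(CC)CC | intermediate
16 | 4‑O‑trimethylsilyl ether of 17 (not isolated) | C=C(C(=O)OC)[C@@H](CO[Si](CC)(CC)CC)[C@H](O[Si](C)(C)C)C/C(C)=C\C[C@H](OCc1ccc(OC)cc1)C(C)=C | intermediate
17 | methyl (3S,4R,6Z,9S)‑4‑hydroxy‑9‑[(4‑methoxybenzyl)oxy]‑6,10‑dimethyl‑2‑methylidene‑3‑{[(triethylsilyl)oxy]methyl}undeca‑6,10‑dienoate | C=C(C(=O)OC)[C@@H](CO[Si](CC)(CC)CC)[C@H](O)C/C(C)=C\C[C@H](OCc1ccc(OC)cc1)C(C)=C | intermediate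
18 | methyl (3S,4R)‑4‑hydroxy‑5‑[(2S,3R)‑3‑{(2S)‑2‑[(4‑methoxybenzyl)oxy]‑3‑methylbut‑3‑en‑1‑yl}‑2‑methyloxiran‑2‑yl]‑2‑methylidene‑3‑{[(triethylsilyl)oxy]methyl}pentanoate | C=C(C(=O)OC)[C@@H](CO[Si](CC)(CC)CC)[C@H](O)C[C@]1(C)O[C@@H]1C[C@H](OCc2ccc(OC)cc2)C(C)=C | intermediate
19 | angelic acid, (2Z)‑2‑methylbut‑2‑enoic acid | C/C=C(/C)C(=O)O | starting material
20 | methyl (3S,4R)‑4‑{[(2Z)‑2‑methylbut‑2‑enoyl]oxy}‑5‑[(2S,3R)‑3‑{(2S)‑2‑[(4‑methoxybenzyl)oxy]‑3‑methylbut‑3‑en‑1‑yl}‑2‑methyloxiran‑2‑yl]‑2‑methylidene‑3‑{[(triethylsilyl)oxy]methyl}pentanoate | C=C(C(=O)OC)[C@@H](CO[Si](CC)(CC)CC)[C@H](OC(=O)/C(C)=C\C)C[C@]1(C)O[C@@H]1C[C@H](OCc2ccc(OC)cc2)C(C)=C | intermediate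
21 | methyl (3S,4R)‑5‑[(2S,3R)‑3‑{(2S)‑3‑(chloromethyl)‑2‑[(4‑methoxybenzyl)oxy]but‑3‑en‑1‑yl}‑2‑methyloxiran‑2‑yl]‑4‑{[(2Z)‑2‑methylbut‑2‑enoyl]oxy}‑2‑methylidene‑3‑{[(triethylsilyl)oxy]methyl}pentanoate | C=C(C(=O)OC)[C@@H](CO[Si](CC)(CC)CC)[C@H](OC(=O)/C(C)=C\C)C[C@]1(C)O[C@@H]1C[C@H](OCc2ccc(OC)cc2)C(=C)CCl | intermediate
22 | methyl (3R,4R)‑5‑[(2S,3R)‑3‑{(2S)‑3‑(chloromethyl)‑2‑[(4‑methoxybenzyl)oxy]but‑3‑en‑1‑yl}‑2‑methyloxiran‑2‑yl]‑3‑formyl‑4‑{[(2Z)‑2‑methylbut‑2‑enoyl]oxy}‑2‑methylidenepentanoate | C=C(C(=O)OC)[C@@H](C=O)[C@H](OC(=O)/C(C)=C\C)C[C@]1(C)O[C@@H]1C[C@H](OCc2ccc(OC)cc2)C(=C)CCl | intermediate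
23 | chromium alkoxide of methyl (1R,3S,6R,7S,8R,10S)‑8‑angeloyloxy‑1,10‑epoxy‑6‑hydroxy‑3‑[(4‑methoxybenzyl)oxy]germacra‑4(15),11(13)‑dien‑12‑oate, drawn as the free 6‑hydroxy ester (not isolated) | COC(=O)C(=C)[C@H]1[C@H](O)CC(=C)[C@@H](OCc2ccc(OC)cc2)C[C@H]3O[C@@]3(C)C[C@H]1OC(=O)/C(C)=C\C | intermediate
24 | (1R,3S,6R,7S,8R,10S)‑8‑angeloyloxy‑1,10‑epoxy‑3‑[(4‑methoxybenzyl)oxy]germacra‑4(15),11(13)‑dien‑12,6‑olide | C=C1C(=O)O[C@@H]2CC(=C)[C@@H](OCc4ccc(OC)cc4)C[C@H]3O[C@@]3(C)C[C@@H](OC(=O)/C(C)=C\C)[C@@H]12 | intermediate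
25 | (1R,3S,4R,6R,7S,8R,10S)‑8‑angeloyloxy‑1,10‑epoxy‑4,15‑dihydroxy‑3‑[(4‑methoxybenzyl)oxy]germacr‑11(13)‑en‑12,6‑olide | C=C1C(=O)O[C@@H]2C[C@@](O)(CO)[C@@H](OCc4ccc(OC)cc4)C[C@H]3O[C@@]3(C)C[C@@H](OC(=O)/C(C)=C\C)[C@@H]12 | intermediate
26 | (1R,3S,4R,6R,7S,8R,10S)‑8‑angeloyloxy‑1,10‑epoxy‑3,4,15‑trihydroxygermacr‑11(13)‑en‑12,6‑olide (CNP0307250.1) | C=C1C(=O)O[C@@H]2C[C@@](O)(CO)[C@@H](O)C[C@H]3O[C@@]3(C)C[C@@H](OC(=O)/C(C)=C\C)[C@@H]12 | target

## Step count and risks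

Total step count: 17. Longest linear sequence: 14 steps (steps 1–6, then 10–17); steps 7–9 make the second fragment.

Three steps most likely to fail:

Step 15 (ring closure plus lactonisation). The aldehyde 22 is epimerisable at C7 and can lose the β‑angelate, the ten‑membered closure competes with oligomerisation, and the C6 face selection rests on open‑chain models. Fallback: set out from chloride 21. Borylation catalysed by zerovalent palladium (Pd2(dba)3, B2pin2, KOAc, DMSO) gives the allylboronate, the 2‑[(pinacolatoboryl)methyl]allyl analogue of 21, F2. Swern oxidation of its primary TES ether as in step 14 gives the boronate aldehyde F3, which is not isolated: on warming in toluene it cyclises by uncatalysed intramolecular allylboration through a closed six‑membered transition state, and the borate closes onto the ester. The route is rejoined at 24.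

Step 10 (asymmetric allylation). Asymmetric chromium allylation with a γ‑substituted 2‑(alkoxycarbonyl)allyl bromide and an isomerisable aldehyde may give low syn/anti or enantiomer ratios, and O8 may lactonise. Fallback: set out from bromide 15 (with aldehyde 10). Palladium‑catalysed borylation (Pd2(dba)3, B2pin2, KOAc) converts 15 into methyl (2E)‑2‑[(4,4,5,5‑tetramethyl‑1,3,2‑dioxaborolan‑2‑yl)methyl]‑4‑[(triethylsilyl)oxy]but‑2‑enoate F1. This adds to 10 under chiral phosphoric acid catalysis (a TRIP‑type BINOL phosphate, toluene, −30 °C) through a chair allylboration in which geometry fixes 7,8‑syn and the acid fixes the aldehyde face. Mild hydrolysis of the borate rejoins the route at 17.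

Step 16 (dihydroxylation). OsO4 might also attack the α‑methylene lactone. Fallback: set out from 24. Conjugate addition of dimethylamine (Me2NH, THF/EtOH, 0 °C) masks the lactone alkene as the 13‑dimethylamino‑11,13‑dihydro adduct F4 (C11 epimers). OsO4/NMO then meets only the exocyclic alkene and gives the amino diol F5. Exhaustive methylation (MeI, MeOH) gives the trimethylammonium iodide F6, and aqueous NaHCO3 eliminates trimethylamine to restore the α‑methylene lactone. The route is rejoined at 25.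

Further compounds

F1 | step 10 | methyl (2E)‑2‑[(4,4,5,5‑tetramethyl‑1,3,2‑dioxaborolan‑2‑yl)methyl]‑4‑[(triethylsilyl)oxy]but‑2‑enoate | COC(=O)/C(CB1OC(C)(C)C(C)(C)O1)=C/CO[Si](CC)(CC)CC
F2 | step 15 | 2‑[(pinacolatoboryl)methyl]allyl analogue of 21 (CH2Cl replaced by CH2Bpin) | C=C(C(=O)OC)[C@@H](CO[Si](CC)(CC)CC)[C@H](OC(=O)/C(C)=C\C)C[C@]1(C)O[C@@H]1C[C@H](OCc2ccc(OC)cc2)C(=C)CB3OC(C)(C)C(C)(C)O3
F3 | step 15 | 2‑[(pinacolatoboryl)methyl]allyl analogue of aldehyde 22 | C=C(C(=O)OC)[C@@H](C=O)[C@H](OC(=O)/C(C)=C\C)C[C@]1(C)O[C@@H]1C[C@H](OCc2ccc(OC)cc2)C(=C)CB3OC(C)(C)C(C)(C)O3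
F4 | step 16 | 13‑(dimethylamino)‑11,13‑dihydro adduct of 24 (C11 epimers) | CN(C)CC1C(=O)O[C@@H]2CC(=C)[C@@H](OCc4ccc(OC)cc4)C[C@H]3O[C@@]3(C)C[C@@H](OC(=O)/C(C)=C\C)[C@@H]12
F5 | step 16 | 13‑(dimethylamino)‑11,13‑dihydro adduct of 25 (C11 epimers) | CN(C)CC1C(=O)O[C@@H]2C[C@@](O)(CO)[C@@H](OCc4ccc(OC)cc4)C[C@H]3O[C@@]3(C)C[C@@H](OC(=O)/C(C)=C\C)[C@@H]12
F6 | step 16 | 13‑(trimethylammonio)‑11,13‑dihydro derivative of 25, iodide (C11 epimers) | C[N+](C)(C)CC1C(=O)O[C@@H]2C[C@@](O)(CO)[C@@H](OCc4ccc(OC)cc4)C[C@H]3O[C@@]3(C)C[C@@H](OC(=O)/C(C)=C\C)[C@@H]12.[I-]
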